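**Strategy in one sentence:** the two achiral halves are joined at C2–C1′ by a catalytic enantioselective 1,4‑addition of a ring‑B/D arylboronic acid to a preformed 8‑prenylchromone, so that ring C is never closed at the stereocenter and the chalcone manifold is never entered.

## Analysis of the target

Euchrenone a17 is a (2S)‑flavanone. Ring A (C4a–C5–C6–C7–C8–C8a) is fused to the dihydropyranone ring C (O1–C2–C3–C4), and ring B (C1′–C6′) carries a fused 2,2‑dimethyldihydropyran, ring D, across C3′/C4′ with its oxygen on C4′. The only stereocenter is C2. It is benzylic to ring B, bound to O1 and β to the C4 carbonyl, and nothing else in the molecule can relay chirality to it.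

C2 is configurationally fragile in two ways. Base opens O1–C2 by E1cB to the 2′‑hydroxychalcone. Acid can ionize the same bond, because C1′ is para to the ring‑D oxygen.

Ring A is 1,2,3,4‑tetrasubstituted: the prenyl group on C8 lies between C8a–O1 and the free C7–OH. Direct electrophilic prenylation of such a ring would favour C6 or oxygen.

The target is the isomer in which the ring‑B prenyl unit is cyclized (ring D) and the ring‑A prenyl unit is not. Acid, divalent palladium with an oxidant, and hydrogenation are therefore all unsafe once the free ortho‑prenylphenol exists.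

Two features are exploited:
- C2–C1′ is the only bond between the A/C half and the B/D half, and in the oxidized form C2 is the electrophilic end of the C2=C3–C4=O unit of a chromone.
- C8 is ortho to O7, so a C5 unit placed on O7 can be delivered to C8 by a [3,3] shift.

## Retrosynthetic reasoning

**15 ⇒ 14 (O7–acyl).** The last step only frees the C7 phenol. An acetate is chosen because it leaves by near‑neutral acyl transfer, which threatens neither the prenyl/phenol pair (acid) nor the O1–C2 bond (base).

**14 ⇒ 6 + 13 (C2–C1′, key disconnection).** This cut divides the skeleton into two flat, achiral pieces of similar size, chromone 6 and arylboronic acid 13. The forward reaction must add the aryl group of 13 to C2 of the C2=C3–C4=O unit with control of the face. The C–C bond formation is irreversible and runs without base, whereas the textbook O1–C2 closure is a reversible oxa‑Michael addition. Ring C is already present in 6, so no ring closure occurs at the stereocenter. The step must also leave the trisubstituted alkene and the aryl acetate untouched.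

**6 ⇒ 5 ⇒ 4 (C8–CH2 of the prenyl group).** The ortho‑prenylphenol 5 is the retron of an aromatic Claisen rearrangement of the 1,1‑dimethylallyl ether 4. The O7–C bond of 4 is absent from the target; it is made on purpose to deliver the C5 unit intramolecularly to C8 and is cleaved in the same event. The C7–C8 bond of the benzopyranone has the higher π‑bond order, which directs the shift to C8 and not to C6. The rearrangement is placed on the achiral chromone, so heating and isomer separation happen before any stereocenter exists. Acetylation of 5 in the same flask gives 6.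

**4 ⇒ 3 ⇒ 1 + 2 (O7–C tertiary).** A tertiary allylic aryl ether cannot be made by direct SN2 alkylation. The tertiary propargylic chloride 2 alkylates phenol 1 under copper assistance to give 3, and semihydrogenation of the alkyne gives 4.

**13 ⇒ 10 ⇒ 7 + 8 (C–B, then ring D).** The boronic acid 13 comes from bromide 10 by halogen–lithium exchange (11) and borylation (12). Ring D of 10 is formed from 4‑bromophenol 7 and isoprene 8 in one acid‑catalysed operation through the ortho‑prenylphenol 9. The bromine blocks the para position and later becomes the boron.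

## Alternatives that were turned down

Alternative 1: (textbook) Disconnection of O1–C2 and C2=C3 of a chalcone. Forward: Claisen–Schmidt condensation to the 2′‑hydroxychalcone A1, then oxa‑Michael closure of ring C. Turned down because the stereocenter would form in the one bond of the target that is reversible under the closing conditions. Simple 2′‑hydroxychalcones such as A1 lack the second activating group at C3 that makes catalytic asymmetric closure selective, and adding and removing one costs steps. The O7 protecting group must then be removed with acid next to the prenyl group. The sequence is linear and sets the stereocenter last under equilibrium.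

Alternative 2: Disconnection of O1–C2, C4–C4a and C3–C4 around carbon monoxide. Forward: three‑component carbonylative Sonogashira coupling and cyclization of an ortho‑iodophenol, carbon monoxide and an arylalkyne to the flavone A2, then enantioselective reduction of C2=C3. Turned down because the multicomponent step builds ring C but no stereocenter. The later asymmetric 1,4‑reduction must attack a β‑carbon deactivated by both O1 and the electron‑rich ring B, it competes with reduction of C4=O, and hydrogen‑based catalysts endanger the prenyl alkene. The iodophenol needed is itself a contiguously tetrasubstituted ring A, so the regiochemical problem is only moved. Closure to the five‑membered aurone also competes.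

Alternative 3: Disconnection of O1–C2 with inversion. Forward: asymmetric aldol of a ring‑A methyl ketone to the (R)‑β‑hydroxy ketone A3, then Mitsunobu cyclization to the (S)‑flavanone. Turned down because the carbinol carbon of A3 is a para‑alkoxybenzylic centre, so the activated oxyphosphonium can ionize and the inversion would leak. Asymmetric acetate‑type aldols of methyl ketones are weakly selective. Stereocenter and ring are made in separate steps, and two protecting‑group operations are needed.

Key step: step 6

Remark: the facial sense of the palladium/pyridine‑oxazoline arylation is assumed to follow that known for cyclic enones, where the (S)‑ligand gives the (R)‑configured β‑carbon. The same spatial mapping predicts (2S)‑14 from the (R)‑ligand; if the opposite sense is found, the (S)‑ligand is used and nothing else changes.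

## Route

Step 1
Reactants: 1 7‑hydroxy‑4H‑chromen‑4‑one; 2 3‑chloro‑3‑methylbut‑1‑yne
Product: 3 7‑[(2‑methylbut‑3‑yn‑2‑yl)oxy]‑4H‑chromen‑4‑one
Conditions: K2CO3, KI, CuI (5 mol %), acetone, 56 °C
Reagents that add atoms: none
Why: Copper‑assisted propargylic substitution (copper acetylide, SN1‑like) puts the tertiary propargyl group on the acidic O7; the chromone ring is inert to K2CO3 in dry acetone, and the weakly basic phenoxide keeps elimination of 2 minor.

Step 2
Reactants: 3 7‑[(2‑methylbut‑3‑yn‑2‑yl)oxy]‑4H‑chromen‑4‑one
Product: 4 7‑[(2‑methylbut‑3‑en‑2‑yl)oxy]‑4H‑chromen‑4‑one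
Conditions: H2 (1 atm), 5% Pd/CaCO3 poisoned with Pb(OAc)2, quinoline, EtOAc, 20 °C
Reagents that add atoms: none
Why: Lindlar semihydrogenation; the terminal alkyne binds the poisoned surface far more strongly than the product alkene or the vinylogous‑ester C2=C3, so uptake should stop after one equivalent of hydrogen.

Step 3
Reactants: 4 7‑[(2‑methylbut‑3‑en‑2‑yl)oxy]‑4H‑chromen‑4‑one
Product: 6 8‑(3‑methylbut‑2‑en‑1‑yl)‑4‑oxo‑4H‑chromen‑7‑yl acetate, via 7‑hydroxy‑8‑prenylchromone 5 (not isolated)
Conditions: o‑xylene, 135 °C; then Ac2O, pyridine, DMAP (cat.), 20 °C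
Reagents that add atoms: acetic anhydride CC(=O)OC(C)=O
Why: Aromatic Claisen rearrangement through a chair [3,3] transition state turns the 1,1‑dimethylallyl ether into the 3,3‑dimethylallyl (prenyl) group on the ortho carbon, and tautomerization gives phenol 5. C8 should be preferred over C6 because the C7–C8 bond has the higher π‑bond order, the same bias that sends 2‑naphthyl allyl ethers to C1. Acetylation in the same flask masks the acidic ortho‑prenylphenol before isolation.

Step 4
Reactants: 7 4‑bromophenol; 8 isoprene
Product: 10 6‑bromo‑2,2‑dimethylchroman, via 4‑bromo‑2‑prenylphenol 9 (not isolated)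
Conditions: Amberlyst 15, THF/heptane, 65 °C
Reagents that add atoms: none
Why: Acid‑catalysed Friedel–Crafts ortho‑prenylation (para position blocked by bromine) gives 9, and Markovnikov hydroalkoxylation of its alkene at the tertiary cation closes ring D in a 6‑endo‑trig mode.

Step 5
Reactants: 10 6‑bromo‑2,2‑dimethylchroman
Product: 13 (2,2‑dimethylchroman‑6‑yl)boronic acid, via aryllithium 11 (not isolated), via lithium triisopropoxyarylborate 12 (not isolated)
Conditions: n‑BuLi, THF, −78 °C; B(OiPr)3, −78 to 20 °C; 1 M HCl
Reagents that add atoms: triisopropyl borate CC(C)OB(OC(C)C)OC(C)C; water O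
Why: Bromine–lithium exchange, trapping of the aryllithium as the borate complex and hydrolysis; the dialkyl ether ring D and the gem‑dimethyl group are inert to n‑BuLi at −78 °C.

Step 6
Reactants: 6 8‑(3‑methylbut‑2‑en‑1‑yl)‑4‑oxo‑4H‑chromen‑7‑yl acetate; 13 (2,2‑dimethylchroman‑6‑yl)boronic acid (2 equiv)
Product: 14 (2S)‑2‑(2,2‑dimethylchroman‑6‑yl)‑8‑(3‑methylbut‑2‑en‑1‑yl)‑4‑oxochroman‑7‑yl acetate
Conditions: Pd(OCOCF3)2 (5 mol %), (R)‑4‑tert‑butyl‑2‑(pyridin‑2‑yl)‑4,5‑dihydro‑1,3‑oxazole (6 mol %), NH4PF6 (30 mol %), H2O (5 equiv), ClCH2CH2Cl, 60 °C, air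
Reagents that add atoms: none
Why: Transmetalation of 13 to the cationic divalent palladium–pyridine‑oxazoline complex gives an arylpalladium species; chromone 6 binds through C2=C3 and inserts so that the aryl group goes to C2 and palladium to C3, and water protonates the resulting palladium enolate faster than β‑hydride elimination occurs, so the metal stays divalent and neither oxidant nor base is needed. The closest known reaction type is the palladium/pyridine‑oxazoline‑catalysed asymmetric conjugate addition of arylboronic acids to cyclic enones and to chromones, which tolerates air and water. No ring is closed: ring C is carried intact from 6 and only changes from a pyranone to a dihydropyranone. The C2 stereocenter is set under catalyst control in the insertion step, where the tert‑butyl group of the oxazoline blocks one quadrant so that the chromone should present the face leading to the 2S configuration with the (R)‑ligand. The step needs 1,4‑ over 1,2‑addition (secured by the carbopalladation mechanism), reaction at the polarized C2=C3 and not at the trisubstituted, unactivated prenyl alkene (which inserts far more slowly), and survival of the aryl acetate (no base is present). The acetate on O7 also keeps the acidic phenol from binding palladium and from a Wacker‑type attack on the prenyl group, and it makes ring A less donating so that C2 is more electrophilic. Because the medium contains no base, 14 cannot reopen to a chalcone and its configuration should be retained. The excess of 13 compensates for protodeboronation of this electron‑rich arylboron partner.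

Step 7
Reactants: 14 (2S)‑2‑(2,2‑dimethylchroman‑6‑yl)‑8‑(3‑methylbut‑2‑en‑1‑yl)‑4‑oxochroman‑7‑yl acetate
Product: 15 Euchrenone a17, (2S)‑2‑(2,2‑dimethylchroman‑6‑yl)‑7‑hydroxy‑8‑(3‑methylbut‑2‑en‑1‑yl)chroman‑4‑one
Conditions: NH4OAc (excess), MeOH/H2O (4:1), 20 °C
Reagents that add atoms: none
Why: Near‑neutral acyl transfer from the activated aryl acetate (para to the C4 carbonyl) to methanol; neither the acid that would cyclize the prenyl group onto O7 nor the base that would open O1–C2 is present, so the C2 configuration should be kept.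

## Compound list

1 | 7‑hydroxy‑4H‑chromen‑4‑one | O=c1ccoc2cc(O)ccc12 | starting material
2 | 3‑chloro‑3‑methylbut‑1‑yne | C#CC(C)(C)Cl | starting material
3 | 7‑[(2‑methylbut‑3‑yn‑2‑yl)oxy]‑4H‑chromen‑4‑one | C#CC(C)(C)Oc1ccc2c(c1)occc2=O | intermediate
4 | 7‑[(2‑methylbut‑3‑en‑2‑yl)oxy]‑4H‑chromen‑4‑one | C=CC(C)(C)Oc1ccc2c(c1)occc2=O | intermediate
5 | 7‑hydroxy‑8‑(3‑methylbut‑2‑en‑1‑yl)‑4H‑chromen‑4‑one | CC(C)=CCc1c(O)ccc2c1occc2=O | intermediate
6 | 8‑(3‑methylbut‑2‑en‑1‑yl)‑4‑oxo‑4H‑chromen‑7‑yl acetate | CC(C)=CCc1c(OC(C)=O)ccc2c1occc2=O | intermediate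
7 | 4‑bromophenol | Oc1ccc(Br)cc1 | starting material
8 | isoprene (2‑methylbuta‑1,3‑diene) | C=CC(C)=C | starting material
9 | 4‑bromo‑2‑(3‑methylbut‑2‑en‑1‑yl)phenol | CC(C)=CCc1cc(Br)ccc1O | intermediate
10 | 6‑bromo‑2,2‑dimethylchroman | CC1(C)CCc2cc(Br)ccc2O1 | intermediate
11 | (2,2‑dimethylchroman‑6‑yl)lithium | [Li]c1ccc2OC(C)(C)CCc2c1 | intermediate
12 | lithium triisopropoxy(2,2‑dimethylchroman‑6‑yl)borate | [Li+].CC(C)O[B-](OC(C)C)(OC(C)C)c1ccc2OC(C)(C)CCc2c1 | intermediate
13 | (2,2‑dimethylchroman‑6‑yl)boronic acid | OB(O)c1ccc2OC(C)(C)CCc2c1 | intermediate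
14 | (2S)‑2‑(2,2‑dimethylchroman‑6‑yl)‑8‑(3‑methylbut‑2‑en‑1‑yl)‑4‑oxochroman‑7‑yl acetate | CC(C)=CCc1c(OC(C)=O)ccc2c1O[C@H](c1ccc3c(c1)CCC(C)(C)O3)CC2=O | intermediate
15 | Euchrenone a17, (2S)‑2‑(2,2‑dimethylchroman‑6‑yl)‑7‑hydroxy‑8‑(3‑methylbut‑2‑en‑1‑yl)chroman‑4‑one | CC(C)=CCc1c(O)ccc2c1O[C@H](c1ccc3c(c1)CCC(C)(C)O3)CC2=O | target

## Step count and risk

Total step count: 7. Longest linear sequence: 5 steps (steps 1, 2, 3, 6, 7 from 1); the arylboron branch contributes steps 4 and 5.

**Step 6 (key step).** Insertion may be slow, because ring A still donates into the chromone and C8 is substituted. Facial selectivity may erode, because the para‑alkoxyaryl group transfers quickly and a less selective, ligand‑poor pathway can compete. Protodeboronation and oxidative homocoupling of 13 may consume the nucleophile.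
Fallback, from 6 and 10, returning at 15: the C2–C1′ union is given up for the O1–C2 closure of alternative 1, run without protecting groups. Aqueous NaOH in EtOH at reflux opens the pyranone of 6 by conjugate addition of hydroxide and retro‑Claisen loss of formate, and cleaves the acetate, to give 1‑[2,4‑dihydroxy‑3‑(3‑methylbut‑2‑en‑1‑yl)phenyl]ethan‑1‑one F1. Aryllithium 11, generated from 10 as in step 5, is formylated with DMF to 2,2‑dimethylchroman‑6‑carbaldehyde F2. Claisen–Schmidt condensation of F1 with F2 (KOH, EtOH/H2O, 20 °C) should give (E)‑1‑[2,4‑dihydroxy‑3‑(3‑methylbut‑2‑en‑1‑yl)phenyl]‑3‑(2,2‑dimethylchroman‑6‑yl)prop‑2‑en‑1‑one F3. NaOAc in refluxing EtOH closes it by oxa‑Michael addition to racemic 2‑(2,2‑dimethylchroman‑6‑yl)‑7‑hydroxy‑8‑(3‑methylbut‑2‑en‑1‑yl)chroman‑4‑one F4. Preparative chromatography on amylose tris(3,5‑dimethylphenylcarbamate) then gives 15. The unwanted (2R)‑2‑(2,2‑dimethylchroman‑6‑yl)‑7‑hydroxy‑8‑(3‑methylbut‑2‑en‑1‑yl)chroman‑4‑one F5 is returned to F4 by brief exposure to base, which equilibrates it through F3.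

**Step 3.** The [3,3] shift may go partly to C6. The tertiary allylic C–O bond may also break heterolytically with loss of isoprene, because the 7‑oxychromone is a good leaving group; this would return 1.
Fallback, from 1, returning at 6: the C5 unit is attached by cross‑coupling instead of rearrangement. N‑Iodosuccinimide in DMF should iodinate ortho to O7 at C8 (same bond‑order bias) to give 7‑hydroxy‑8‑iodo‑4H‑chromen‑4‑one F6. Ac2O/pyridine gives 8‑iodo‑4‑oxo‑4H‑chromen‑7‑yl acetate F7. Stille coupling with tributyl(3‑methylbut‑2‑en‑1‑yl)stannane (Pd(PPh3)4, DMF, 90 °C) transfers the prenyl group through its α‑carbon and gives 6.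

**Step 4.** O‑prenylation, alkylation at both ortho positions, oligomerization of isoprene, and slow ortho‑alkylation of the bromine‑deactivated ring may lower the throughput.
Fallback, from 7 and 2, returning at 10: ring D is built by a propargyl Claisen sequence. Alkylation of 7 with 2 (K2CO3, KI, CuI, acetone) gives 1‑bromo‑4‑[(2‑methylbut‑3‑yn‑2‑yl)oxy]benzene F8. Heating in N,N‑diethylaniline at 190 °C brings about [3,3] shift, enolization, 1,5‑hydrogen shift and 6π‑electrocyclization to 6‑bromo‑2,2‑dimethyl‑2H‑chromene F9. Hydrogenation of the cis‑disubstituted alkene with H2 and RhCl(PPh3)3, which leaves the aryl bromide intact, gives 10.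

**Step 7.** If the medium turns basic, reversible opening of ring C at O1–C2 may cause partial racemization; acyl transfer may also stall.
Fallback, from 5 (isolated after the thermal stage of step 3), returning at 15: the phenol is carried as a silyl ether that is cleaved by acidic fluoride. Chlorotriisopropylsilane and imidazole in DMF give 8‑(3‑methylbut‑2‑en‑1‑yl)‑7‑[(triisopropylsilyl)oxy]‑4H‑chromen‑4‑one F10. The conditions of step 6 with 13 should give (2S)‑2‑(2,2‑dimethylchroman‑6‑yl)‑8‑(3‑methylbut‑2‑en‑1‑yl)‑7‑[(triisopropylsilyl)oxy]chroman‑4‑one F11. Et3N·3HF in THF at 20 °C removes the silyl group without generating a free phenoxide and gives 15.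

## Further compounds

F1 | step 6 | 1‑[2,4‑dihydroxy‑3‑(3‑methylbut‑2‑en‑1‑yl)phenyl]ethan‑1‑one | CC(C)=CCc1c(O)ccc(C(C)=O)c1O
F2 | step 6 | 2,2‑dimethylchroman‑6‑carbaldehyde | O=Cc1ccc2OC(C)(C)CCc2c1
F3 | step 6 | (E)‑1‑[2,4‑dihydroxy‑3‑(3‑methylbut‑2‑en‑1‑yl)phenyl]‑3‑(2,2‑dimethylchroman‑6‑yl)prop‑2‑en‑1‑one | CC(C)=CCc1c(O)ccc(C(=O)/C=C/c2ccc3OC(C)(C)CCc3c2)c1O
F4 | step 6 | racemic 2‑(2,2‑dimethylchroman‑6‑yl)‑7‑hydroxy‑8‑(3‑methylbut‑2‑en‑1‑yl)chroman‑4‑one | CC(C)=CCc1c(O)ccc2c1OC(c1ccc3c(c1)CCC(C)(C)O3)CC2=O
F5 | step 6 | (2R)‑2‑(2,2‑dimethylchroman‑6‑yl)‑7‑hydroxy‑8‑(3‑methylbut‑2‑en‑1‑yl)chroman‑4‑one | CC(C)=CCc1c(O)ccc2c1O[C@@H](c1ccc3c(c1)CCC(C)(C)O3)CC2=O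
F6 | step 3 | 7‑hydroxy‑8‑iodo‑4H‑chromen‑4‑one | O=c1ccoc2c(I)c(O)ccc12
F7 | step 3 | 8‑iodo‑4‑oxo‑4H‑chromen‑7‑yl acetate | CC(=O)Oc1ccc2c(c1I)occc2=O
F8 | step 4 | 1‑bromo‑4‑[(2‑methylbut‑3‑yn‑2‑yl)oxy]benzene | C#CC(C)(C)Oc1ccc(Br)cc1
F9 | step 4 | 6‑bromo‑2,2‑dimethyl‑2H‑chromene | CC1(C)C=Cc2cc(Br)ccc2O1
F10 | step 7 | 8‑(3‑methylbut‑2‑en‑1‑yl)‑7‑[(triisopropylsilyl)oxy]‑4H‑chromen‑4‑one | CC(C)=CCc1c(O[Si](C(C)C)(C(C)C)C(C)C)ccc2c1occc2=O
F11 | step 7 | (2S)‑2‑(2,2‑dimethylchroman‑6‑yl)‑8‑(3‑methylbut‑2‑en‑1‑yl)‑7‑[(triisopropylsilyl)oxy]chroman‑4‑one | CC(C)=CCc1c(O[Si](C(C)C)(C(C)C)C(C)C)ccc2c1O[C@H](c1ccc3c(c1)CCC(C)(C)O3)CC2=O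
A1 | alternative 1 | (E)‑1‑[2‑hydroxy‑4‑(methoxymethoxy)‑3‑(3‑methylbut‑2‑en‑1‑yl)phenyl]‑3‑(2,2‑dimethylchroman‑6‑yl)prop‑2‑en‑1‑one | COCOc1ccc(C(=O)/C=C/c2ccc3OC(C)(C)CCc3c2)c(O)c1CC=C(C)C
A2 | alternative 2 | 2‑(2,2‑dimethylchroman‑6‑yl)‑7‑hydroxy‑8‑(3‑methylbut‑2‑en‑1‑yl)‑4H‑chromen‑4‑one | CC(C)=CCc1c(O)ccc2c1oc(-c1ccc3OC(C)(C)CCc3c1)cc2=O
A3 | alternative 3 | (3R)‑3‑(2,2‑dimethylchroman‑6‑yl)‑3‑hydroxy‑1‑[2‑hydroxy‑4‑(methoxymethoxy)‑3‑(3‑methylbut‑2‑en‑1‑yl)phenyl]propan‑1‑one | COCOc1ccc(C(=O)C[C@@H](O)c2ccc3OC(C)(C)CCc3c2)c(O)c1CC=C(C)C
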